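**Assumption:** lupalbigenin (6,3'-diprenylgenistein) has no stereocentres and no E/Z-defined alkenes, so "single enantiomer" does not apply; the target is the SMILES exactly as given.

## Retrosynthetic overview

1. Target ⇒ cut both aryl–prenyl bonds (C6–CH2 and C3'–CH2) by a double aromatic [3,3] Claisen of genistein 7,4'-bis(1,1-dimethylallyl) ether. The new element is a covalent O5/O4 boron chelate that steers the ring-A shift to C6 instead of C8.
2. Bis(1,1-dimethylallyl) ether ⇒ bis(1,1-dimethylpropargyl) ether (Lindlar) ⇒ genistein (Cu-catalysed O-propargylation of the 7- and 4'-OH; the chelated 5-OH is left alone).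
3. Genistein ⇒ 2,4,6,4'-tetrahydroxydeoxybenzoin + one carbon from DMF ⇒ phloroglucinol + 4-hydroxyphenylacetic acid.
4. Ring order: rings A and B are bought as arenes; ring C (γ-pyranone) is closed in step 2; no further rings are formed. No protecting groups.

## Route

**Step 1**
Reactants: 1, phloroglucinol; 2, 4-hydroxyphenylacetic acid
Product: 3, 2-(4-hydroxyphenyl)-1-(2,4,6-trihydroxyphenyl)ethan-1-one
Conditions: BF3·OEt2 (neat), 85 °C, 2 h; then aq. NaOAc
Reagents that add atoms: 4-hydroxyphenylacetic acid (2), OC(=O)Cc1ccc(O)cc1
Why: BF3-mediated Friedel–Crafts (Houben–Hoesch-type) C-acylation of the symmetric, highly nucleophilic phloroglucinol gives a single regioisomer, and the BF3-chelated ketone product resists over-acylation.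

**Step 2**
Reactants: 3, the deoxybenzoin; 4, N,N-dimethylformamide
Product: 5, genistein (5,7-dihydroxy-3-(4-hydroxyphenyl)-4H-chromen-4-one)
Conditions: BF3·OEt2, DMF, 50 °C; then MsCl/DMF, 90 °C, 2 h; H2O
Reagents that add atoms: DMF (4), CN(C)C=O (supplies C2–H)
Why: Deoxybenzoin isoflavone synthesis: Vilsmeier-type formylation of the activated CH2 followed by cyclodehydration onto an ortho OH closes the pyranone; the two ortho OH groups are equivalent, so only one product can form.

**Step 3**
Reactants: 5, genistein; 6, 3-chloro-3-methylbut-1-yne (2.4 equiv)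
Product: 7, 5-hydroxy-7-[(2-methylbut-3-yn-2-yl)oxy]-3-{4-[(2-methylbut-3-yn-2-yl)oxy]phenyl}-4H-chromen-4-one
Conditions: CuCl2·2H2O (2 mol %), DBU (2.6 equiv), MeCN/DMF, 0 °C → rt
Reagents that add atoms: 3-chloro-3-methylbut-1-yne (6), C#CC(C)(C)Cl
Why: Copper-catalysed propargylic etherification (Cu-acetylide/allenylidene, Godfrey-type) O-alkylates only the two acidic, non-chelated phenoxides (7-OH, 4'-OH); the 5-OH stays locked in its hydrogen bond to C4=O and base is limiting.

**Step 4**
Reactants: 7, the bis(propargyl) ether
Product: 8, 5-hydroxy-7-[(2-methylbut-3-en-2-yl)oxy]-3-{4-[(2-methylbut-3-en-2-yl)oxy]phenyl}-4H-chromen-4-one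
Conditions: H2 (1 atm), Lindlar catalyst, quinoline, EtOAc, rt, stop at 2 equiv H2; chromatograph on Et3N-washed silica, store cold
Reagents that add atoms: none (H2 only)
Why: Lindlar semi-hydrogenation stops terminal alkynes at the alkene, and the chromone C2=C3 bond (vinylogous ester) and aryl ethers are inert to poisoned Pd at 1 atm.

**Step 5 (key step)**
Reactants: 8, the bis(1,1-dimethylallyl) ether
Product: 9, lupalbigenin (5,7-dihydroxy-3-[4-hydroxy-3-(3-methylbut-2-en-1-yl)phenyl]-6-(3-methylbut-2-en-1-yl)-4H-chromen-4-one)
Conditions: Ph2B–O–BPh2 (0.55 equiv), 4 Å MS, 2,6-lutidine (0.2 equiv), PhMe, 40 °C, 1 h (forms the O5,O4–BPh2 chelate in situ); then 110–120 °C (sealed), 8 h; then HOCH2CH2NH2, THF/MeOH, rt (removes boron as 2-aminoethyl diphenylborinate); chromatography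
Reagents that add atoms: none (the boron template is removed)
Why: Proposed new method: a boron-chelate-directed double aromatic Claisen rearrangement. The covalent O5–BPh2←O4 chelate (a benzo-fused boron β-diketonate) fixes ring-A π-bonds as C4a=C5/C6=C7, so the 7-O-(1,1-dimethylallyl) group shifts [3,3] across C7=C6: the C6 dienone keeps the chelate's O5–C5=C4a–C4=O4 delocalisation, whereas the C8 dienone would break it. The allyl inversion of the tertiary ether delivers a linear prenyl at C6, and the 4'-ether rearranges normally to C3' (both ortho sites equivalent). Closest known reaction types are the thermal ortho-Claisen of aryl 1,1-dimethylallyl ethers and the hydrogen-bond ("chelation") regiocontrol seen with 4-allyloxy-2-hydroxyacetophenones; a covalent chelate as a traceless regiocontrol element for a chromone O7→C6 Claisen is not described, and unassisted 5-hydroxy-7-allyloxychromones typically give 6-/8-mixtures.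

## Compound list

1 | phloroglucinol | Oc1cc(O)cc(O)c1 | starting material
2 | 4-hydroxyphenylacetic acid | OC(=O)Cc1ccc(O)cc1 | starting material
3 | 2-(4-hydroxyphenyl)-1-(2,4,6-trihydroxyphenyl)ethan-1-one | O=C(Cc1ccc(O)cc1)c1c(O)cc(O)cc1O | intermediate
4 | N,N-dimethylformamide | CN(C)C=O | starting material (C1 source)
5 | genistein | O=c1c(-c2ccc(O)cc2)coc2cc(O)cc(O)c12 | intermediate
6 | 3-chloro-3-methylbut-1-yne | C#CC(C)(C)Cl | starting material
7 | genistein 7,4'-bis(1,1-dimethylpropargyl) ether | O=c1c(-c2ccc(OC(C)(C)C#C)cc2)coc2cc(OC(C)(C)C#C)cc(O)c12 | intermediate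
8 | genistein 7,4'-bis(1,1-dimethylallyl) ether | O=c1c(-c2ccc(OC(C)(C)C=C)cc2)coc2cc(OC(C)(C)C=C)cc(O)c12 | intermediate
9 | lupalbigenin | CC(C)=CCc1cc(-c2coc3cc(O)c(CC=C(C)C)c(O)c3c2=O)ccc1O | target

## Summary

Total steps: 5. Longest linear sequence: 5 (fully linear, protecting-group-free).

Steps most likely to fail:

1. **Step 5 (proposed new step).** Risks: incomplete C6 selectivity (giving the 8,3'-diprenyl isomer), loss of isoprene from the tertiary ethers, and steric or electronic retardation by the chelate. Fallback (known chemistry, different logic — migrate from O5, whose only free ortho carbon is C6): genistein 5 → selective 7-O-MOM ether (MOMCl, K2CO3) → 5,4'-di-O-allyl ether (allyl bromide, K2CO3, DMF) → thermal double ortho-Claisen (PhNEt2, 190 °C) to the 6,3'-diallyl compound → double cross-metathesis with 2-methyl-2-butene (Grubbs II) → MOM removal (dilute HCl/MeOH).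

2. **Step 3.** Risks: incomplete bis-etherification, some 5-O-alkylation, or hydrolysis/elimination of the tertiary propargylic chloride. Fallback: drop the alkyne route and make 8 directly from 5 by Pd(0)-catalysed Tsuji–Trost O-(1,1-dimethylallyl)ation with tert-butyl 2-methylbut-3-en-2-yl carbonate (Pd(PPh3)4, THF, 0 °C), which also removes step 4.

3. **Step 4.** Risks: over-reduction to tert-amyl ethers or stalling at the mono-alkene. Fallback: replace hydrogenation with Ru-catalysed hydrosilylation of the terminal alkynes ([Cp*Ru(MeCN)3]PF6, Et3SiH) followed by protodesilylation (TBAF/CuI) to give the terminal alkenes.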